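Abbreviations and locants: TBS = tert-butyldimethylsilyl, TBSO = its silyl ether. The core is numbered as a furo[3,2-c]pyran-4-one (O1, C2, C3, C3a, C4, O5, C6, C7, C7a). Ring A is the catechol, ring B the dihydrofuran, ring C the fused 2-pyranone, ring D the pendant 4-hydroxy-2-pyranone (primed locants).

## The problem

The target 21 is a 2,3-dihydro-4H-furo[3,2-c]pyran-4-one: a dihydrofuran (ring B: O1, C2, C3, C3a, C7a) that shares its C3a=C7a double bond with a 2-pyranone (ring C: C3a, C4, O5, C6, C7, C7a). C2 carries catechol ring A, C3 is bonded to C6' of a free 4-hydroxy-2-pyranone (ring D), and C6 carries an (E)-4-hydroxystyryl arm. C2 and C3 are the only stereocentres; they are vicinal, trans and both S, and with no remote centre to relay from, their absolute sense must come from a catalyst or an auxiliary. They are not equally robust. The C2–O1 bond is a benzylic ether of an electron-rich arene whose oxygen belongs to a vinylogous acid, so acid can ionise it; reclosure returns the trans isomer as long as C3 is intact, so C3 can control C2 but not the reverse. The C3–H bond turns acidic as soon as C3 carries a carbonyl group or ring D, and its deprotonation invites β-elimination of O1, which erases both centres. The catechol (oxidation), the two lactones and the acidic 4-hydroxy group of ring D (bases, nucleophiles) and the styryl alkene (hydrogenation, electrophiles) call for silyl ethers on the phenols, a neutral closure of ring D and a mild fluoride finish. The enabling feature is the array O1–C7a=C3a–C4(=O), a cyclic β-alkoxy acrylate whose γ-carbon is C7. Ring C with its styryl arm is therefore a 2-methyl-4,5-dihydrofuran-3-carboxylate lengthened at the methyl group by one cinnamoyl unit, and the stereochemical problem shrinks to a monocyclic dihydrofuran whose C3 substituent can be kept non-acidifying.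

## Retrosynthesis

**Protecting groups.** Target 21 is traced to its tris-silyl ether 20; only three O–Si bonds are cut. Silyl ethers are preferred to benzyl or methyl ethers because their removal needs neither hydrogen (styryl alkene) nor a strong Lewis acid (C2–O1). The forward reaction must be a buffered fluoride cleavage that is not basic enough to touch the C3–H.

**Ring D.** In 20 the lactone bond O1'–C2' and the bond C5'–C6' are cut. This leads through acylketene 19 to δ-keto dioxinone 18, then to carbinol 17, and finally to aldehyde 15 and the four-carbon reagent 16. Cutting C3–C6' instead would require a carbanion or cation at C3, the centre that must not be disturbed. The chosen cut asks only for a one-carbon handle on C3 and closes ring D by heat alone. Aldehyde 15 is simpler than 20 by a whole heterocycle. The forward steps must add a dienolate to an enolisable aldehyde faster than they deprotonate it.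

**Masking the handle.** Aldehyde 15 is traced to its dimethyl acetal 14. No skeletal bond is cut, but the C3–H loses its acidity, which is what the base-mediated construction of ring C requires. The forward hydrolysis must be brief and cold.

**Ring C (key disconnection).** In 14 the bonds C6–C7 and O5–C4 are cut, giving dihydrofuran ester 9 and cinnamoyl Weinreb amide 12. The neighbouring cut through ring B would leave a preformed styrylpyranone that must be cyclopropanated or alkylated at its acidic C3 position. The cut through ring C instead leaves a small chiral dihydrofuran that already holds four of the six ring C atoms at the right oxidation level. The forward reaction must metalate the methyl group of 9 selectively, acylate the dienolate at its γ-carbon in a 1,2 sense, and lactonise the resulting keto ester.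

**The styryl arm.** Amide 12 is cut at its alkene into the commercial aldehyde 10 and phosphonate 11. A stabilised phosphonate anion should deliver the (E)-alkene in one step, with the phenol already protected.

**Ring B.** In 9 the O1–C5 bond is cut and a C3–C5 bond (dihydrofuran locants) is restored, which leads to acetyl cyclopropane ester 8. A direct [3+2] union of an acetoacetate with a cinnamyl unit has the right regiochemistry but no dependable absolute control. The donor–acceptor cyclopropane, in contrast, is available in enantioenriched form, and its ring expansion touches only the aryl-bearing carbon. Cyclopropane 8 is the acetal of aldehyde 7. The acetal is installed first so that the carbon that relays chirality is not enolisable while the benzylic bond is broken.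

**The stereocentres.** Cyclopropane 7 is cut at its two bonds to C1, giving enal 4 and bromo keto ester 6. The forward Michael-initiated ring closure under iminium and enamine catalysis sets both CH centres in one operation from two achiral components.

**Starting materials.** Enal 4 is cut at its alkene into aldehyde 2 and the formyl ylide 3; 2 is the bis-silyl ether of commercial 1; 6 is the bromination product of methyl acetoacetate 5.

## Roads not taken

**Alternative 1:** Ring B is cut at C2–C3 and O1–C7a. The forward key step is an auxiliary-controlled syn-aldol addition of the titanium enolate (TiCl4, amine base) of the pyranon-3-ylacetyl oxazolidinone A1 to aldehyde 2. The titanium aldolate oxygen then displaces the 4-methoxy group of ring C by addition–elimination and gives A2. Its merits are convergence, a stoichiometric auxiliary with a well-understood transition state, and the fact that a syn aldol maps onto the trans ring. On this last point the alternative is at least as trustworthy as an organocatalytic cascade. Its weak points are specific to this target: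
- The enolate of A1 is doubly stabilised and the aldehyde is electron-rich, so the aldol is reversible.
- A titanium aldolate is a poor nucleophile for substitution at a vinylogous carbonate, and dehydration competes.
- In A2 the C3–H is α to an imide carbonyl while O1 is a good β-leaving group. Removing the auxiliary or making a Claisen bond toward ring D therefore risks opening ring B.
- Reductive cleavage to the aldehyde would only rejoin the chosen route at 15, with no steps saved.

The chosen plan sets a less classical stereo-defining step against this, but it never places an acidifying group on C3 while rings B and C are being made.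

**Alternative 2:** Ring B is cut at C3–C3a, C2–C3 and O1–C2 into three components: 4-hydroxypyranone A3, ring D aldehyde A4 and the ylide of a chiral benzylic sulfonium salt A5. A5 is made from a single enantiomer of the sulfide, chosen for the (2S,3S) product; which one is needed is left open. Knoevenagel condensation of A3 with A4 would give a 3-ylidene pyrandione. The ylide adds in conjugate fashion and the enolate oxygen displaces the sulfide to give A6, the fully protected target. In step economy this road is clearly better: the whole skeleton, ring D included, arises in one operation and only deprotection follows. Its weak points: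
- Multicomponent dihydrofuran syntheses of this kind rest on carbonyl-stabilised ylides that coexist with an acidic 4-hydroxypyranone. A benzylic ylide is far more basic and would be quenched by A3.
- The ylidene intermediate is prone to capture a second molecule of A3.
- The sulfonium salt of a bis-siloxybenzyl group solvolyses easily.
- Absolute control would rest on a reversible betaine formation with a very stabilised enolate.
- A6 is formed under base with its acidic C3–H already in place.

The chosen plan is roughly twice as long. Against that it sets a stereo-defining step of a known type and a C3–H that stays non-acidic until the last four steps.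

**Alternative 3:** Ring B is cut at O1–C2 with the bond C3a–C2 restored. This leads to spirocyclopropane A8, made from bromopyranone A7 and enal 4 by the same Michael and alkylation sequence as in step 4. Ionisation of C3a–C2 with Sc(OTf)3 and reclosure through the C7a oxygen would give aldehyde A9, which is the same compound as 15. The stereochemical logic equals that of the chosen plan, and the road is shorter by about four steps because ring C and the styryl arm arrive ready-made. Its weak points lie in the partners:
- A7 is the bromide of a vinylogous acid. Its anion is a weak carbon nucleophile, it can transfer bromine to the enamine, and 4-hydroxypyranones tend to give Michael and hemiacetal products with enals.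
- The spiro acceptor with a para-siloxyaryl donor should open already in the presence of the amine catalyst, at a moment when the formyl group is free. The carbon that must relay chirality is then enolisable, and it cannot be masked beforehand.

The chosen plan pays for its extra steps with an acyclic α-bromo β-keto ester of proven type in the cyclopropanation and an acetal installed before any ionisation. It also forms ring C late from an exchangeable cinnamoyl unit.

Key step: step 8

Assumption: 7 and 8 are carried as mixtures of epimers at the quaternary cyclopropane carbon and 17 as a mixture of carbinol epimers, because both centres become trigonal later; their SMILES leave these centres undefined.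

## Route

Step 1
Reactants: 1 3,4-dihydroxybenzaldehyde
Product: 2 3,4-bis(TBSO)benzaldehyde
Conditions: TBSCl (2.4 equiv), imidazole (5 equiv), DMF, 0 °C to rt
Reagents that add atoms: tert-butyldimethylsilyl chloride, CC(C)(C)[Si](C)(C)Cl
Why: Imidazole-promoted silylation of phenols; aryl TBS ethers should tolerate the amide bases, Lewis acids and heat used later and fall to fluoride at the end.

Step 2
Reactants: 2 3,4-bis(TBSO)benzaldehyde; 3 (triphenylphosphoranylidene)acetaldehyde
Product: 4 (E)-3-[3,4-bis(TBSO)phenyl]prop-2-enal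
Conditions: 3 (1.05 equiv), toluene, 80 °C
Reagents that add atoms: none
Why: Wittig olefination with a formyl-stabilised ylide homologates the aromatic aldehyde by two carbons and should give the (E)-enal; near-stoichiometric ylide and moderate temperature limit a second homologation.

Step 3
Reactants: 5 methyl acetoacetate
Product: 6 methyl 2-bromo-3-oxobutanoate (racemic)
Conditions: N-bromosuccinimide (1.05 equiv), NH4OAc (10 mol %), Et2O, rt
Reagents that add atoms: N-bromosuccinimide, O=C1CCC(=O)N1Br
Why: Electrophilic α-bromination of a β-keto ester through its enol; one equivalent of the reagent should stop at the monobromide, which is used without storage.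

Step 4
Reactants: 4 (E)-3-[3,4-bis(TBSO)phenyl]prop-2-enal; 6 methyl 2-bromo-3-oxobutanoate
Product: 7 methyl (2S,3R)-1-acetyl-2-[3,4-bis(TBSO)phenyl]-3-formylcyclopropane-1-carboxylate (aryl and formyl trans)
Conditions: (S)-2-[diphenyl(trimethylsilyloxy)methyl]pyrrolidine (20 mol %), 2,6-lutidine (1.2 equiv), CH2Cl2, 0 °C to rt
Reagents that add atoms: none
Why: Michael-initiated ring closure under iminium then enamine catalysis, the known organocatalytic cyclopropanation of enals with α-bromo β-keto esters. The bulky silyloxydiphenylmethyl group shields one face of the (E)-iminium ion, so the bromo keto ester should add to the Si face of the β-carbon; the enamine then displaces bromide (3-exo-tet), which places aryl and formyl trans and sets C2 as S and C3 as R.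

Step 5
Reactants: 7 methyl (2S,3R)-1-acetyl-2-[3,4-bis(TBSO)phenyl]-3-formylcyclopropane-1-carboxylate
Product: 8 methyl (2S,3R)-1-acetyl-2-[3,4-bis(TBSO)phenyl]-3-(dimethoxymethyl)cyclopropane-1-carboxylate
Conditions: HC(OMe)3 (3 equiv), pyridinium p-toluenesulfonate (5 mol %), MeOH, rt
Reagents that add atoms: trimethyl orthoformate, COC(OC)OC; methanol, CO
Why: Acid-catalysed acetalisation with the orthoformate as water scavenger; the aldehyde reacts far faster than the hindered acetyl ketone, and the weak acid should not open the cyclopropane. The acetal removes the acidity of the adjacent C–H before the ring expansion.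

Step 6
Reactants: 8 methyl (2S,3R)-1-acetyl-2-[3,4-bis(TBSO)phenyl]-3-(dimethoxymethyl)cyclopropane-1-carboxylate
Product: 9 methyl (4S,5S)-5-[3,4-bis(TBSO)phenyl]-4-(dimethoxymethyl)-2-methyl-4,5-dihydrofuran-3-carboxylate
Conditions: Sc(OTf)3 (5 mol %), 4 Å molecular sieves, CH2Cl2, 0 °C to rt
Reagents that add atoms: none
Why: Cloke–Wilson rearrangement of a donor–acceptor cyclopropane: Sc(OTf)3 chelates the β-keto ester, the C1–C2 bond ionises to a para-siloxy-stabilised benzylic cation and a scandium enolate, and the ketone enolate oxygen closes on the cation. The acetal-bearing carbon is untouched and directs the aryl group anti to itself (5S, trans); reversibility of the C–O bond works toward the same isomer, and both C1 epimers of 8 converge.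

Step 7
Reactants: 10 4-(TBSO)benzaldehyde; 11 diethyl {2-[methoxy(methyl)amino]-2-oxoethyl}phosphonate
Product: 12 (E)-N-methoxy-N-methyl-3-[4-(TBSO)phenyl]prop-2-enamide
Conditions: NaH (1.1 equiv), THF, 0 °C to rt
Reagents that add atoms: none
Why: Horner–Wadsworth–Emmons olefination with a stabilised phosphonate anion, which should give the (E)-enamide; NaH in THF leaves the aryl silyl ether alone.

Step 8
Reactants: 9 methyl (4S,5S)-5-[3,4-bis(TBSO)phenyl]-4-(dimethoxymethyl)-2-methyl-4,5-dihydrofuran-3-carboxylate; 12 (E)-N-methoxy-N-methyl-3-[4-(TBSO)phenyl]prop-2-enamide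
Product: 14 (2S,3S)-2-[3,4-bis(TBSO)phenyl]-3-(dimethoxymethyl)-6-[(E)-2-(4-(TBSO)phenyl)ethenyl]-2,3-dihydro-4H-furo[3,2-c]pyran-4-one, via δ-keto ester 13 (not isolated)
Conditions: LiN(iPr)2 (1.1 equiv), THF, –78 °C; 12 (1.2 equiv), –78 to –20 °C; AcOH (1.5 equiv); then 1,8-diazabicyclo[5.4.0]undec-7-ene (3 equiv), THF, 50 °C
Reagents that add atoms: none
Why: LiN(iPr)2 should remove a proton from the C2 methyl group of 9, which lies syn to the ester and is the only position whose anion is conjugated through C2=C3 into the ester; the ring C–H next to it is not activated because its substituent is an acetal. The γ-carbon of this dienolate adds to the carbonyl of 12 and forms C6–C7; the N-methoxy chelate holds the tetrahedral adduct, so neither a second addition nor proton transfer to unreacted dienolate occurs and one equivalent of 9 suffices. Acetic acid releases δ-keto ester 13, and the amidine base then enolises the new ketone toward C7; the enol oxygen attacks the neighbouring ester carbonyl and expels methoxide, a 6-exo-trig acyl substitution that forms O5–C4 and closes ring C as a 2-pyranone. The closest known reaction type is the γ-acylation of lithium dienolates of β-alkoxycrotonates (a vinylogous Claisen condensation) followed by lactonisation to 4-alkoxy-6-substituted 2-pyranones. No stereocentre is formed, and C2 and C3 of 14 are carried over from 9 because neither C–H is acidic under these conditions. Attack through the γ-carbon and not the α-carbon is secured by the fully substituted, ring-bound α-carbon; 1,2-addition is favoured over conjugate addition by the low Michael reactivity of an enamide that the para-siloxy group deactivates further. The ring holds ester and ketomethylene cis, so closure needs no alkene isomerisation, and the (E)-alkene arrives intact from 12.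

Step 9
Reactants: 14 (2S,3S)-2-[3,4-bis(TBSO)phenyl]-3-(dimethoxymethyl)-6-[(E)-2-(4-(TBSO)phenyl)ethenyl]-2,3-dihydro-4H-furo[3,2-c]pyran-4-one
Product: 15 (2S,3S)-2-[3,4-bis(TBSO)phenyl]-4-oxo-6-[(E)-2-(4-(TBSO)phenyl)ethenyl]-2,3-dihydro-4H-furo[3,2-c]pyran-3-carbaldehyde
Conditions: CF3CO2H/H2O (1:1), CHCl3, 0 °C; used crude at once
Reagents that add atoms: water, O
Why: Acid-catalysed hydrolysis of a dimethyl acetal; aryl silyl ethers should survive brief cold aqueous acid. The aldehyde is not chromatographed because its C3–H is now acidic.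

Step 10
Reactants: 15 (2S,3S)-2-[3,4-bis(TBSO)phenyl]-4-oxo-6-[(E)-2-(4-(TBSO)phenyl)ethenyl]-2,3-dihydro-4H-furo[3,2-c]pyran-3-carbaldehyde; 16 2,2,6-trimethyl-4H-1,3-dioxin-4-one
Product: 17 6-{2-hydroxy-2-[(2S,3R)-2-[3,4-bis(TBSO)phenyl]-4-oxo-6-[(E)-2-(4-(TBSO)phenyl)ethenyl]-2,3-dihydro-4H-furo[3,2-c]pyran-3-yl]ethyl}-2,2-dimethyl-4H-1,3-dioxin-4-one (carbinol epimers; ring substituents trans as in 15, the descriptor at C3 changes by priority only)
Conditions: 16 (1.5 equiv), LiN(SiMe3)2 (1.5 equiv), THF, –78 °C; then 15, –78 °C; AcOH quench at –78 °C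
Reagents that add atoms: none
Why: Vinylogous aldol addition of the lithium dienolate of 16 through its γ-carbon, a standard entry to δ-hydroxy dioxinones; at –78 °C addition to the aldehyde should outpace α-deprotonation. The new carbinol centre is of no consequence because it is oxidised next.

Step 11
Reactants: 17 δ-hydroxy dioxinone (carbinol epimers)
Product: 18 6-{2-oxo-2-[(2S,3S)-2-[3,4-bis(TBSO)phenyl]-4-oxo-6-[(E)-2-(4-(TBSO)phenyl)ethenyl]-2,3-dihydro-4H-furo[3,2-c]pyran-3-yl]ethyl}-2,2-dimethyl-4H-1,3-dioxin-4-one
Conditions: Dess–Martin periodinane (1.5 equiv), NaHCO3, CH2Cl2, 0 °C to rt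
Reagents that add atoms: none
Why: Dess–Martin oxidation of a secondary alcohol under buffered, non-basic conditions, the usual way to δ-keto dioxinones; silyl ethers, the alkene and the C3–H should be left alone.

Step 12
Reactants: 18 δ-keto dioxinone
Product: 20 (2S,3S)-2-[3,4-bis(TBSO)phenyl]-3-(4-hydroxy-2-oxo-2H-pyran-6-yl)-6-[(E)-2-(4-(TBSO)phenyl)ethenyl]-2,3-dihydro-4H-furo[3,2-c]pyran-4-one, via acylketene 19 (not isolated)
Conditions: toluene (dilute), 110 °C
Reagents that add atoms: none
Why: Thermal retro-hetero-Diels–Alder loss of acetone from the dioxinone gives acylketene 19, whose ketene carbon is captured by the enol oxygen of the δ-ketone to close ring D as the 4-hydroxy-2-pyranone. The conditions are neutral, so no base comes near the C3–H.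

Step 13
Reactants: 20 tris-silyl ether of the target
Product: 21 (2S,3S)-2-(3,4-dihydroxyphenyl)-3-(4-hydroxy-2-oxo-2H-pyran-6-yl)-6-[(E)-2-(4-hydroxyphenyl)ethenyl]-2,3-dihydro-4H-furo[3,2-c]pyran-4-one (CNP0330607.1)
Conditions: HF·pyridine, THF/pyridine, 0 °C to rt
Reagents that add atoms: none
Why: Fluoride cleavage of three aryl silyl ethers; pyridine-buffered HF avoids the basic phenoxide and fluoride conditions that could open ring B by β-elimination, and it is too weakly acidic to ionise C2–O1.

## Compound list

1 | 3,4-dihydroxybenzaldehyde | O=Cc1ccc(O)c(O)c1 | starting material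
2 | 3,4-bis(TBSO)benzaldehyde | O=Cc1ccc(O[Si](C)(C)C(C)(C)C)c(O[Si](C)(C)C(C)(C)C)c1 | intermediate
3 | (triphenylphosphoranylidene)acetaldehyde | O=CC=P(c1ccccc1)(c1ccccc1)c1ccccc1 | starting material
4 | (E)-3-[3,4-bis(TBSO)phenyl]prop-2-enal | O=C/C=C/c1ccc(O[Si](C)(C)C(C)(C)C)c(O[Si](C)(C)C(C)(C)C)c1 | intermediate
5 | methyl acetoacetate | COC(=O)CC(C)=O | starting material
6 | methyl 2-bromo-3-oxobutanoate (racemic) | COC(=O)C(Br)C(C)=O | intermediate
7 | methyl (2S,3R)-1-acetyl-2-[3,4-bis(TBSO)phenyl]-3-formylcyclopropane-1-carboxylate (C1 epimers) | COC(=O)C1(C(C)=O)[C@H](c2ccc(O[Si](C)(C)C(C)(C)C)c(O[Si](C)(C)C(C)(C)C)c2)[C@H]1C=O | intermediate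
8 | methyl (2S,3R)-1-acetyl-2-[3,4-bis(TBSO)phenyl]-3-(dimethoxymethyl)cyclopropane-1-carboxylate (C1 epimers) | COC(=O)C1(C(C)=O)[C@H](c2ccc(O[Si](C)(C)C(C)(C)C)c(O[Si](C)(C)C(C)(C)C)c2)[C@H]1C(OC)OC | intermediate
9 | methyl (4S,5S)-5-[3,4-bis(TBSO)phenyl]-4-(dimethoxymethyl)-2-methyl-4,5-dihydrofuran-3-carboxylate | COC(OC)[C@H]1C(C(=O)OC)=C(C)O[C@@H]1c1ccc(O[Si](C)(C)C(C)(C)C)c(O[Si](C)(C)C(C)(C)C)c1 | intermediate
10 | 4-(TBSO)benzaldehyde | O=Cc1ccc(O[Si](C)(C)C(C)(C)C)cc1 | starting material
11 | diethyl {2-[methoxy(methyl)amino]-2-oxoethyl}phosphonate | CCOP(=O)(CC(=O)N(C)OC)OCC | starting material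
12 | (E)-N-methoxy-N-methyl-3-[4-(TBSO)phenyl]prop-2-enamide | CON(C)C(=O)/C=C/c1ccc(O[Si](C)(C)C(C)(C)C)cc1 | intermediate
13 | methyl (4S,5S)-5-[3,4-bis(TBSO)phenyl]-4-(dimethoxymethyl)-2-[(E)-2-oxo-4-(4-(TBSO)phenyl)but-3-enyl]-4,5-dihydrofuran-3-carboxylate (not isolated) | COC(OC)[C@H]1C(C(=O)OC)=C(CC(=O)/C=C/c2ccc(O[Si](C)(C)C(C)(C)C)cc2)O[C@@H]1c1ccc(O[Si](C)(C)C(C)(C)C)c(O[Si](C)(C)C(C)(C)C)c1 | intermediate
14 | (2S,3S)-2-[3,4-bis(TBSO)phenyl]-3-(dimethoxymethyl)-6-[(E)-2-(4-(TBSO)phenyl)ethenyl]-2,3-dihydro-4H-furo[3,2-c]pyran-4-one | COC(OC)[C@H]1c2c(cc(/C=C/c3ccc(O[Si](C)(C)C(C)(C)C)cc3)oc2=O)O[C@@H]1c1ccc(O[Si](C)(C)C(C)(C)C)c(O[Si](C)(C)C(C)(C)C)c1 | intermediate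
15 | (2S,3S)-2-[3,4-bis(TBSO)phenyl]-4-oxo-6-[(E)-2-(4-(TBSO)phenyl)ethenyl]-2,3-dihydro-4H-furo[3,2-c]pyran-3-carbaldehyde | O=C[C@H]1c2c(cc(/C=C/c3ccc(O[Si](C)(C)C(C)(C)C)cc3)oc2=O)O[C@@H]1c1ccc(O[Si](C)(C)C(C)(C)C)c(O[Si](C)(C)C(C)(C)C)c1 | intermediate
16 | 2,2,6-trimethyl-4H-1,3-dioxin-4-one | CC1=CC(=O)OC(C)(C)O1 | starting material
17 | 6-{2-hydroxy-2-[(2S,3R)-2-[3,4-bis(TBSO)phenyl]-4-oxo-6-[(E)-2-(4-(TBSO)phenyl)ethenyl]-2,3-dihydro-4H-furo[3,2-c]pyran-3-yl]ethyl}-2,2-dimethyl-4H-1,3-dioxin-4-one (carbinol epimers) | CC1(C)OC(CC(O)[C@H]2c3c(cc(/C=C/c4ccc(O[Si](C)(C)C(C)(C)C)cc4)oc3=O)O[C@@H]2c2ccc(O[Si](C)(C)C(C)(C)C)c(O[Si](C)(C)C(C)(C)C)c2)=CC(=O)O1 | intermediate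
18 | 6-{2-oxo-2-[(2S,3S)-2-[3,4-bis(TBSO)phenyl]-4-oxo-6-[(E)-2-(4-(TBSO)phenyl)ethenyl]-2,3-dihydro-4H-furo[3,2-c]pyran-3-yl]ethyl}-2,2-dimethyl-4H-1,3-dioxin-4-one | CC1(C)OC(CC(=O)[C@H]2c3c(cc(/C=C/c4ccc(O[Si](C)(C)C(C)(C)C)cc4)oc3=O)O[C@@H]2c2ccc(O[Si](C)(C)C(C)(C)C)c(O[Si](C)(C)C(C)(C)C)c2)=CC(=O)O1 | intermediate
19 | 5-[(2S,3S)-2-[3,4-bis(TBSO)phenyl]-4-oxo-6-[(E)-2-(4-(TBSO)phenyl)ethenyl]-2,3-dihydro-4H-furo[3,2-c]pyran-3-yl]pent-1-ene-1,3,5-trione (acylketene, not isolated) | O=C=CC(=O)CC(=O)[C@H]1c2c(cc(/C=C/c3ccc(O[Si](C)(C)C(C)(C)C)cc3)oc2=O)O[C@@H]1c1ccc(O[Si](C)(C)C(C)(C)C)c(O[Si](C)(C)C(C)(C)C)c1 | intermediate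
20 | (2S,3S)-2-[3,4-bis(TBSO)phenyl]-3-(4-hydroxy-2-oxo-2H-pyran-6-yl)-6-[(E)-2-(4-(TBSO)phenyl)ethenyl]-2,3-dihydro-4H-furo[3,2-c]pyran-4-one | O=c1cc(O)cc([C@H]2c3c(cc(/C=C/c4ccc(O[Si](C)(C)C(C)(C)C)cc4)oc3=O)O[C@@H]2c2ccc(O[Si](C)(C)C(C)(C)C)c(O[Si](C)(C)C(C)(C)C)c2)o1 | intermediate
21 | (2S,3S)-2-(3,4-dihydroxyphenyl)-3-(4-hydroxy-2-oxo-2H-pyran-6-yl)-6-[(E)-2-(4-hydroxyphenyl)ethenyl]-2,3-dihydro-4H-furo[3,2-c]pyran-4-one | O=c1cc(O)cc([C@H]2c3c(cc(/C=C/c4ccc(O)cc4)oc3=O)O[C@@H]2c2ccc(O)c(O)c2)o1 | target

## Step count and risks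

Total step count: 13. Longest linear sequence: 11 steps (1, 2, 4, 5, 6, 8, 9, 10, 11, 12, 13); steps 3 and 7 are one-step side branches.

**Step 8 (key step).** The most likely failures are slow ring closure of 13, partial loss of aryl silyl groups under the amidine base, and to a lesser extent conjugate addition of the dienolate to the enamide. Fallback, from 9: the same two bonds are made at the aldehyde oxidation level. (E)-3-[4-(TBSO)phenyl]prop-2-enal F1, obtained from 10 and 3 by the Wittig reaction of step 2, is added to the lithium dienolate of 9. The δ-alkoxide closes on the ester in the cold (the kavalactone-type vinylogous aldol lactonisation) and gives (2S,3S)-2-[3,4-bis(TBSO)phenyl]-3-(dimethoxymethyl)-6-[(E)-2-(4-(TBSO)phenyl)ethenyl]-2,3,6,7-tetrahydro-4H-furo[3,2-c]pyran-4-one F2. Dehydrogenation of F2 with 2,3-dichloro-5,6-dicyano-1,4-benzoquinone returns to the route at 14.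

**Step 4.** The electron-rich enal may form its iminium ion slowly, so that an uncatalysed, base-mediated addition erodes the enantioselectivity; premature opening of the cyclopropane under the amine conditions is a second concern. Fallback, from 4 and 5: 4 is converted with trimethyl orthoformate into (E)-3-[3,4-bis(TBSO)phenyl]prop-2-enal dimethyl acetal F3. Oxidative radical [3+2] annulation of 5 with F3 by Mn(OAc)3 in acetic acid should give the trans-dihydrofuran as a racemate: the keto ester radical adds to the alkene carbon next to the acetal, and the benzylic radical is oxidised and captured by the ketone oxygen. The racemate is 9 together with its enantiomer methyl (4R,5R)-5-[3,4-bis(TBSO)phenyl]-4-(dimethoxymethyl)-2-methyl-4,5-dihydrofuran-3-carboxylate F4. Preparative chromatography on a chiral stationary phase removes F4 and the route is rejoined at 9.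

**Step 6.** The Lewis acid may ionise the acetal in place of the cyclopropane (loss of methanol, then aromatisation to a furan), or the closure may be incompletely trans-selective. Fallback, from 7 (step 5 is skipped): the ring is expanded before the acetal exists, by nucleophilic catalysis with MgI2. Iodide opens the cyclopropane at the benzylic carbon and the magnesium enolate oxygen displaces iodide; two inversions give net retention and hence the trans product methyl (4S,5S)-5-[3,4-bis(TBSO)phenyl]-4-formyl-2-methyl-4,5-dihydrofuran-3-carboxylate F5. Acetalisation of F5 as in step 5 rejoins the route at 9.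

**Step 10.** The basic dienolate may deprotonate C3 of 15 instead of adding; β-elimination of O1 and reclosure would then cause racemisation. Fallback, from 15 and 16: 16 is converted with LiN(SiMe3)2 and Me3SiCl into [(2,2-dimethyl-6-methylidene-6H-1,3-dioxin-4-yl)oxy]trimethylsilane F6. F6 adds to 15 under BF3·OEt2 at –78 °C (vinylogous Mukaiyama aldol) with no base present, and aqueous work-up rejoins the route at 17.

## Further compounds

F1 | step 8 | (E)-3-[4-(TBSO)phenyl]prop-2-enal | O=C/C=C/c1ccc(O[Si](C)(C)C(C)(C)C)cc1
F2 | step 8 | (2S,3S)-2-[3,4-bis(TBSO)phenyl]-3-(dimethoxymethyl)-6-[(E)-2-(4-(TBSO)phenyl)ethenyl]-2,3,6,7-tetrahydro-4H-furo[3,2-c]pyran-4-one (C6 epimers) | COC(OC)[C@H]1C2=C(CC(/C=C/c3ccc(O[Si](C)(C)C(C)(C)C)cc3)OC2=O)O[C@@H]1c1ccc(O[Si](C)(C)C(C)(C)C)c(O[Si](C)(C)C(C)(C)C)c1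
F3 | step 4 | (E)-3-[3,4-bis(TBSO)phenyl]prop-2-enal dimethyl acetal | COC(OC)/C=C/c1ccc(O[Si](C)(C)C(C)(C)C)c(O[Si](C)(C)C(C)(C)C)c1
F4 | step 4 | methyl (4R,5R)-5-[3,4-bis(TBSO)phenyl]-4-(dimethoxymethyl)-2-methyl-4,5-dihydrofuran-3-carboxylate | COC(OC)[C@@H]1C(C(=O)OC)=C(C)O[C@H]1c1ccc(O[Si](C)(C)C(C)(C)C)c(O[Si](C)(C)C(C)(C)C)c1
F5 | step 6 | methyl (4S,5S)-5-[3,4-bis(TBSO)phenyl]-4-formyl-2-methyl-4,5-dihydrofuran-3-carboxylate | O=C[C@H]1C(C(=O)OC)=C(C)O[C@@H]1c1ccc(O[Si](C)(C)C(C)(C)C)c(O[Si](C)(C)C(C)(C)C)c1
F6 | step 10 | [(2,2-dimethyl-6-methylidene-6H-1,3-dioxin-4-yl)oxy]trimethylsilane | C=C1C=C(O[Si](C)(C)C)OC(C)(C)O1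
A1 | alternative 1 | (S)-4-benzyl-3-{2-[4-methoxy-2-oxo-6-[(E)-2-(4-(TBSO)phenyl)ethenyl]-2H-pyran-3-yl]acetyl}oxazolidin-2-one | COc1cc(/C=C/c2ccc(O[Si](C)(C)C(C)(C)C)cc2)oc(=O)c1CC(=O)N1[C@@H](Cc2ccccc2)COC1=O
A2 | alternative 1 | (S)-4-benzyl-3-{(2S,3S)-2-[3,4-bis(TBSO)phenyl]-4-oxo-6-[(E)-2-(4-(TBSO)phenyl)ethenyl]-2,3-dihydro-4H-furo[3,2-c]pyran-3-carbonyl}oxazolidin-2-one | O=C([C@H]1c2c(cc(/C=C/c3ccc(O[Si](C)(C)C(C)(C)C)cc3)oc2=O)O[C@@H]1c1ccc(O[Si](C)(C)C(C)(C)C)c(O[Si](C)(C)C(C)(C)C)c1)N1[C@@H](Cc2ccccc2)COC1=O
A3 | alternative 2 | 4-hydroxy-6-[(E)-2-(4-(TBSO)phenyl)ethenyl]-2H-pyran-2-one | O=c1cc(O)cc(/C=C/c2ccc(O[Si](C)(C)C(C)(C)C)cc2)o1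
A4 | alternative 2 | 4-(methoxymethoxy)-2-oxo-2H-pyran-6-carbaldehyde | COCOc1cc(C=O)oc(=O)c1
A5 | alternative 2 | 1-[3,4-bis(TBSO)benzyl]-trans-2,5-dimethylthiolan-1-ium trifluoromethanesulfonate (the structure does not show the hand of the sulfide) | CC1CCC(C)[S+]1Cc1ccc(O[Si](C)(C)C(C)(C)C)c(O[Si](C)(C)C(C)(C)C)c1.[O-]S(=O)(=O)C(F)(F)F
A6 | alternative 2 | (2S,3S)-2-[3,4-bis(TBSO)phenyl]-3-[4-(methoxymethoxy)-2-oxo-2H-pyran-6-yl]-6-[(E)-2-(4-(TBSO)phenyl)ethenyl]-2,3-dihydro-4H-furo[3,2-c]pyran-4-one | O=c1cc(OCOC)cc([C@H]2c3c(cc(/C=C/c4ccc(O[Si](C)(C)C(C)(C)C)cc4)oc3=O)O[C@@H]2c2ccc(O[Si](C)(C)C(C)(C)C)c(O[Si](C)(C)C(C)(C)C)c2)o1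
A7 | alternative 3 | 3-bromo-4-hydroxy-6-[(E)-2-(4-(TBSO)phenyl)ethenyl]-2H-pyran-2-one | O=c1oc(/C=C/c2ccc(O[Si](C)(C)C(C)(C)C)cc2)cc(O)c1Br
A8 | alternative 3 | 1-[3,4-bis(TBSO)phenyl]-4,8-dioxo-6-[(E)-2-(4-(TBSO)phenyl)ethenyl]-5-oxaspiro[2.5]oct-6-ene-2-carbaldehyde (aryl and formyl trans, CH centres in the sense of 7, spiro centre undefined) | O=C1C=C(/C=C/c3ccc(O[Si](C)(C)C(C)(C)C)cc3)OC(=O)C12[C@H](c4ccc(O[Si](C)(C)C(C)(C)C)c(O[Si](C)(C)C(C)(C)C)c4)[C@H]2C=O
A9 | alternative 3 | (2S,3S)-2-[3,4-bis(TBSO)phenyl]-4-oxo-6-[(E)-2-(4-(TBSO)phenyl)ethenyl]-2,3-dihydro-4H-furo[3,2-c]pyran-3-carbaldehyde (identical with 15) | O=C[C@H]1c2c(cc(/C=C/c3ccc(O[Si](C)(C)C(C)(C)C)cc3)oc2=O)O[C@@H]1c1ccc(O[Si](C)(C)C(C)(C)C)c(O[Si](C)(C)C(C)(C)C)c1
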